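**Retrosynthetic overview**
1. The pyranone is attached last: Tsuji–Trost C3-allylation of 4-hydroxy-6-methyl-2H-pyran-2-one 20 with the allylic carbonate 19.
2. The carbocycle is cut at the bond between the carbinol carbon and the neighbouring ring CH2. Acyclic iodo aldehyde 14 closes to cyclohexanol 17 in a chromium-mediated radical–polar cascade that also creates the exocyclic methylene and the carbinol stereocentre.
3. Enabling feature: the 1,1-disubstituted cyclopropane of 14. Its quaternary carbon (the future methylidene-bearing ring carbon) carries the CH2I group, and its two equivalent CH2 groups become the two adjacent ring CH2 carbons. Strain-release opening unmasks the alkene and a homoallyl carbon nucleophile, which faces a non-enolisable CMe2–CHO aldehyde.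
4. 14 comes from farnesol: terminal degradation to aldehyde 5, Wittig to enal 7, enantioselective Mukaiyama–Michael addition of ketene acetal 8 (sets the side-chain-bearing stereocentre and the gem-dimethyl carbon), then α-methylenation, reduction, directed cyclopropanation, iodination and ester-to-aldehyde reduction.
5. Ring order: temporary cyclopropane (step 8), then the cyclohexane (step 11, cyclopropane consumed); the pyranone ring is brought in intact (step 14).

Key step: step 11

Remark: the target is read as the cis ring isomer, (1R,3S)-3-hydroxy-2,2-dimethyl-6-methylidenecyclohexyl, with hydroxyl and side chain both equatorial and two E trisubstituted alkenes. TBDPS = tert-butyldiphenylsilyl.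

**Route**

Step 1
Reactants: 1 (2E,6E)-farnesol
Product: 2 tert-butyl(diphenyl){[(2E,6E)-3,7,11-trimethyldodeca-2,6,10-trien-1-yl]oxy}silane
Conditions: TBDPSCl, imidazole, DMF, 0 °C to rt
Reagents that add atoms: tert-butyl(chloro)diphenylsilane, CC(C)(C)[Si](Cl)(c1ccccc1)c1ccccc1
Why: Standard silylation of a primary allylic alcohol gives a silyl ether that should survive every step up to the fluoride deprotection in step 12.

Step 2
Reactants: 2 farnesyl TBDPS ether
Product: 4 tert-butyl{[(2E,6E)-9-(3,3-dimethyloxiran-2-yl)-3,7-dimethylnona-2,6-dien-1-yl]oxy}diphenylsilane (racemic), via bromohydrin 3 (not isolated)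
Conditions: NBS, THF/H2O, 0 °C; then K2CO3, MeOH, rt
Reagents that add atoms: water, O
Why: Terminal-selective bromohydrin formation (water opens the bromonium ion of the most accessible, electron-rich terminal alkene at its tertiary carbon) followed by intramolecular Williamson closure gives the terminal epoxide, whose configuration is irrelevant because it is cleaved in step 3.

Step 3
Reactants: 4 terminal epoxide
Product: 5 (4E,8E)-10-(TBDPS-oxy)-4,8-dimethyldeca-4,8-dienal
Conditions: H5IO6, THF/Et2O, 0 °C
Reagents that add atoms: none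
Why: Periodic acid hydrates the epoxide at its tertiary carbon and cleaves the resulting glycol (Malaprade-type cleavage), which excises acetone and should leave the alkenes and the silyl ether untouched.

Step 4
Reactants: 5 aldehyde; 6 (triphenylphosphoranylidene)acetaldehyde
Product: 7 (2E,6E,10E)-12-(TBDPS-oxy)-6,10-dimethyldodeca-2,6,10-trienal
Conditions: toluene, 80 °C
Reagents that add atoms: none
Why: Wittig olefination with a stabilised ylide should give the E enal, the Michael acceptor for step 5.

Step 5
Reactants: 7 enal; 8 1-methoxy-2-methyl-1-(trimethylsilyloxy)prop-1-ene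
Product: 9 methyl (3R,6E,10E)-12-(TBDPS-oxy)-2,2,6,10-tetramethyl-3-(2-oxoethyl)dodeca-6,10-dienoate
Conditions: (2S,5S)-5-benzyl-2-tert-butyl-3-methylimidazolidin-4-one·CF3CO2H (20 mol %), CH2Cl2/H2O, −40 °C
Reagents that add atoms: none
Why: Iminium-catalysed Mukaiyama–Michael addition: the chiral imidazolidinone forms an E iminium ion with one face shielded, so the ketene acetal should add to the Re face of C3 of 7 and create in one bond the gem-dimethyl quaternary carbon and the adjacent (R) stereocentre (the enantiomeric catalyst is used if the facial sense proves opposite).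

Step 6
Reactants: 9 ester aldehyde
Product: 10 methyl (3R,6E,10E)-12-(TBDPS-oxy)-2,2,6,10-tetramethyl-3-(3-oxoprop-1-en-2-yl)dodeca-6,10-dienoate
Conditions: 37% aq. CH2O, pyrrolidine (10 mol %), EtCO2H (10 mol %), i-PrOH, 45 °C
Reagents that add atoms: formaldehyde, C=O
Why: Amine-catalysed α-methylenation (Mannich condensation with formaldehyde, then elimination) acts at the only enolisable position, and the congested allylic stereocentre should resist dienamine formation and so keep its configuration.

Step 7
Reactants: 10 2-substituted acrolein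
Product: 11 methyl (3R,6E,10E)-12-(TBDPS-oxy)-3-(3-hydroxyprop-1-en-2-yl)-2,2,6,10-tetramethyldodeca-6,10-dienoate
Conditions: NaBH4, CeCl3·7H2O, MeOH, −20 °C
Reagents that add atoms: none
Why: Luche reduction should give clean 1,2-reduction of the enal to the allylic alcohol without touching the hindered methyl ester (the hydroxy ester is carried on without delay to avoid lactonisation).

Step 8
Reactants: 11 allylic alcohol
Product: 12 methyl (3R,6E,10E)-12-(TBDPS-oxy)-3-[1-(hydroxymethyl)cyclopropyl]-2,2,6,10-tetramethyldodeca-6,10-dienoate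
Conditions: Et2Zn, CH2I2, CH2Cl2, −10 to 0 °C
Reagents that add atoms: diiodomethane, ICI
Why: Hydroxyl-directed Simmons–Smith (Furukawa) cyclopropanation: the zinc alkoxide should deliver the carbenoid to the adjacent 1,1-disubstituted alkene much faster than to the three undirected trisubstituted alkenes, and no stereocentre arises because the two ring CH2 groups are equivalent.

Step 9
Reactants: 12 cyclopropylmethanol
Product: 13 methyl (3S,6E,10E)-12-(TBDPS-oxy)-3-[1-(iodomethyl)cyclopropyl]-2,2,6,10-tetramethyldodeca-6,10-dienoate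
Conditions: PPh3, I2, imidazole, CH2Cl2, 0 °C
Reagents that add atoms: iodine, II
Why: Appel-type iodination by SN2 displacement of the alkoxyphosphonium ion under non-ionising conditions should avoid cyclopropylcarbinyl cation rearrangement (the descriptor changes to S only because CH2I raises the CIP rank of the cyclopropyl carbon).

Step 10
Reactants: 13 iodo ester
Product: 14 (3S,6E,10E)-12-(TBDPS-oxy)-3-[1-(iodomethyl)cyclopropyl]-2,2,6,10-tetramethyldodeca-6,10-dienal
Conditions: i-Bu2AlH (1.1 equiv), CH2Cl2, −78 °C; MeOH, then aq. potassium sodium tartrate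
Reagents that add atoms: none
Why: Partial reduction of the α-quaternary methyl ester should stop at the tetrahedral aluminium hemiacetal at −78 °C and release the non-enolisable aldehyde on work-up, the primary iodide being inert at this temperature.

Step 11
Reactants: 14 iodo aldehyde
Product: 17 (1S,3R)-3-[(3E,7E)-9-(TBDPS-oxy)-3,7-dimethylnona-3,7-dien-1-yl]-2,2-dimethyl-4-methylidenecyclohexan-1-ol, via homoallyl radical 15 (not isolated), via alkylchromium dichloride 16 (not isolated)
Conditions: CrCl2 (6 equiv), cobalt phthalocyanine CoPc (C32H16CoN8, 10 mol %), DMF, 30 °C, slow addition of 14 (high dilution); aq. NH4Cl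
Reagents that add atoms: none
Why: Proposed new method: monovalent cobalt (CoPc reduced by CrCl2) converts the primary iodide of 14 into the (1-alkylcyclopropyl)methyl radical, whose strain-driven ring opening (at either of the two equivalent ring bonds, one of the fastest radical rearrangements) should outrun capture by divalent chromium and give homoallyl radical 15 with the exocyclic methylene in place; divalent chromium then traps 15 as alkylchromium 16 (trivalent chromium), which adds to the aldehyde. The closest known reaction type is the cobalt-catalysed alkyl Nozaki–Hiyama–Kishi addition of primary alkyl iodides to aldehydes, in which radical intermediates can rearrange before chromium capture; new here are the cyclopropylcarbinyl-to-homoallyl relay and its use for ring closure. The cyclohexane closes in the 6-exo mode (the nucleophilic CH2 attacks the carbonyl carbon, oxygen outside the ring). The carbinol stereocentre is controlled by the existing stereocentre through a chair-like transition state with the side chain and the chromium-bound oxygen both equatorial, which should give the cis (1S,3R) alcohol. The step needs ring opening before metalation (early capture would close a spiro five-membered ring) and chemoselectivity for the aldehyde; radical generation, high dilution and the tolerance of organochromium reagents for alkenes and silyl ethers should secure this, while in the substrate the two equivalent cyclopropane CH2 groups remove any regiochemical choice and the gem-dimethyl group blocks enolisation and favours cyclisation.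

Step 12
Reactants: 17 silyl ether
Product: 18 (1S,3R)-3-[(3E,7E)-9-hydroxy-3,7-dimethylnona-3,7-dien-1-yl]-2,2-dimethyl-4-methylidenecyclohexan-1-ol
Conditions: Bu4NF, THF, 0 °C to rt
Reagents that add atoms: none
Why: Fluoride-mediated desilylation (Si–F bond formation) should free the primary allylic alcohol without affecting the alkenes or the stereocentres.

Step 13
Reactants: 18 diol
Product: 19 (2E,6E)-9-[(1R,3S)-3-hydroxy-2,2-dimethyl-6-methylidenecyclohexyl]-3,7-dimethylnona-2,6-dien-1-yl methyl carbonate
Conditions: ClCO2Me (1.1 equiv), pyridine, CH2Cl2, −20 to 0 °C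
Reagents that add atoms: methyl chloroformate, COC(Cl)=O
Why: Chemoselective acylation: the unhindered primary allylic alcohol should react far faster than the secondary alcohol flanked by the gem-dimethyl carbon.

Step 14
Reactants: 19 allylic carbonate; 20 4-hydroxy-6-methyl-2H-pyran-2-one
Product: 21 sartorypyrone D, 4-hydroxy-3-[(2E,6E)-9-[(1R,3S)-3-hydroxy-2,2-dimethyl-6-methylidenecyclohexyl]-3,7-dimethylnona-2,6-dien-1-yl]-6-methyl-2H-pyran-2-one
Conditions: Pd(PPh3)4 (5 mol %), THF, 40 °C
Reagents that add atoms: none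
Why: Tsuji–Trost allylation: ionisation of the carbonate by zerovalent palladium releases methoxide, which deprotonates the acidic pyranone, and the soft C3 nucleophile should attack the less hindered primary terminus of the syn π-allyl complex with retention of the E alkene, while any O-allyl product re-ionises and is funnelled to the C-allyl product.

**Compound list**
1 | (2E,6E)-farnesol | CC(C)=CCC/C(C)=C/CC/C(C)=C/CO | starting material
2 | tert-butyl(diphenyl){[(2E,6E)-3,7,11-trimethyldodeca-2,6,10-trien-1-yl]oxy}silane | CC(C)=CCC/C(C)=C/CC/C(C)=C/CO[Si](c1ccccc1)(c1ccccc1)C(C)(C)C | intermediate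
3 | (6E,10E)-3-bromo-12-(TBDPS-oxy)-2,6,10-trimethyldodeca-6,10-dien-2-ol (racemic bromohydrin) | CC(C)(O)C(Br)CC/C(C)=C/CC/C(C)=C/CO[Si](c1ccccc1)(c1ccccc1)C(C)(C)C | intermediate (not isolated)
4 | tert-butyl{[(2E,6E)-9-(3,3-dimethyloxiran-2-yl)-3,7-dimethylnona-2,6-dien-1-yl]oxy}diphenylsilane (racemic) | CC1(C)OC1CC/C(C)=C/CC/C(C)=C/CO[Si](c1ccccc1)(c1ccccc1)C(C)(C)C | intermediate
5 | (4E,8E)-10-(TBDPS-oxy)-4,8-dimethyldeca-4,8-dienal | O=CCC/C(C)=C/CC/C(C)=C/CO[Si](c1ccccc1)(c1ccccc1)C(C)(C)C | intermediate
6 | (triphenylphosphoranylidene)acetaldehyde | O=CC=P(c1ccccc1)(c1ccccc1)c1ccccc1 | starting material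
7 | (2E,6E,10E)-12-(TBDPS-oxy)-6,10-dimethyldodeca-2,6,10-trienal | O=C/C=C/CC/C(C)=C/CC/C(C)=C/CO[Si](c1ccccc1)(c1ccccc1)C(C)(C)C | intermediate
8 | 1-methoxy-2-methyl-1-(trimethylsilyloxy)prop-1-ene | COC(O[Si](C)(C)C)=C(C)C | starting material
9 | methyl (3R,6E,10E)-12-(TBDPS-oxy)-2,2,6,10-tetramethyl-3-(2-oxoethyl)dodeca-6,10-dienoate | COC(=O)C(C)(C)[C@@H](CC=O)CC/C(C)=C/CC/C(C)=C/CO[Si](c1ccccc1)(c1ccccc1)C(C)(C)C | intermediate
10 | methyl (3R,6E,10E)-12-(TBDPS-oxy)-2,2,6,10-tetramethyl-3-(3-oxoprop-1-en-2-yl)dodeca-6,10-dienoate | COC(=O)C(C)(C)[C@@H](C(=C)C=O)CC/C(C)=C/CC/C(C)=C/CO[Si](c1ccccc1)(c1ccccc1)C(C)(C)C | intermediate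
11 | methyl (3R,6E,10E)-12-(TBDPS-oxy)-3-(3-hydroxyprop-1-en-2-yl)-2,2,6,10-tetramethyldodeca-6,10-dienoate | COC(=O)C(C)(C)[C@@H](C(=C)CO)CC/C(C)=C/CC/C(C)=C/CO[Si](c1ccccc1)(c1ccccc1)C(C)(C)C | intermediate
12 | methyl (3R,6E,10E)-12-(TBDPS-oxy)-3-[1-(hydroxymethyl)cyclopropyl]-2,2,6,10-tetramethyldodeca-6,10-dienoate | COC(=O)C(C)(C)[C@@H](C1(CO)CC1)CC/C(C)=C/CC/C(C)=C/CO[Si](c1ccccc1)(c1ccccc1)C(C)(C)C | intermediate
13 | methyl (3S,6E,10E)-12-(TBDPS-oxy)-3-[1-(iodomethyl)cyclopropyl]-2,2,6,10-tetramethyldodeca-6,10-dienoate (same spatial arrangement as 12) | COC(=O)C(C)(C)[C@@H](C1(CI)CC1)CC/C(C)=C/CC/C(C)=C/CO[Si](c1ccccc1)(c1ccccc1)C(C)(C)C | intermediate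
14 | (3S,6E,10E)-12-(TBDPS-oxy)-3-[1-(iodomethyl)cyclopropyl]-2,2,6,10-tetramethyldodeca-6,10-dienal | O=CC(C)(C)[C@@H](C1(CI)CC1)CC/C(C)=C/CC/C(C)=C/CO[Si](c1ccccc1)(c1ccccc1)C(C)(C)C | intermediate
15 | 3-[(3R,6E,10E)-12-(TBDPS-oxy)-2,2,6,10-tetramethyl-1-oxododeca-6,10-dien-3-yl]but-3-en-1-yl radical | O=CC(C)(C)[C@@H](C(=C)C[CH2])CC/C(C)=C/CC/C(C)=C/CO[Si](c1ccccc1)(c1ccccc1)C(C)(C)C | intermediate (not isolated)
16 | dichloro{3-[(3R,6E,10E)-12-(TBDPS-oxy)-2,2,6,10-tetramethyl-1-oxododeca-6,10-dien-3-yl]but-3-en-1-yl}chromium (solvent ligands omitted) | O=CC(C)(C)[C@@H](C(=C)CC[Cr](Cl)Cl)CC/C(C)=C/CC/C(C)=C/CO[Si](c1ccccc1)(c1ccccc1)C(C)(C)C | intermediate (not isolated)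
17 | (1S,3R)-3-[(3E,7E)-9-(TBDPS-oxy)-3,7-dimethylnona-3,7-dien-1-yl]-2,2-dimethyl-4-methylidenecyclohexan-1-ol | C=C1CC[C@H](O)C(C)(C)[C@@H]1CC/C(C)=C/CC/C(C)=C/CO[Si](c1ccccc1)(c1ccccc1)C(C)(C)C | intermediate
18 | (1S,3R)-3-[(3E,7E)-9-hydroxy-3,7-dimethylnona-3,7-dien-1-yl]-2,2-dimethyl-4-methylidenecyclohexan-1-ol | C=C1CC[C@H](O)C(C)(C)[C@@H]1CC/C(C)=C/CC/C(C)=C/CO | intermediate
19 | (2E,6E)-9-[(1R,3S)-3-hydroxy-2,2-dimethyl-6-methylidenecyclohexyl]-3,7-dimethylnona-2,6-dien-1-yl methyl carbonate | C=C1CC[C@H](O)C(C)(C)[C@@H]1CC/C(C)=C/CC/C(C)=C/COC(=O)OC | intermediate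
20 | 4-hydroxy-6-methyl-2H-pyran-2-one | Cc1cc(O)cc(=O)o1 | starting material
21 | sartorypyrone D | C=C1CC[C@H](O)C(C)(C)[C@@H]1CC/C(C)=C/CC/C(C)=C/Cc1c(O)cc(C)oc1=O | target

**Step count and risks**

Total step count: 14. Longest linear sequence: 14 steps (1 to 21); 6, 8 and 20 are purchased.

Most likely to fail, first: step 11 (proposed new method). The radical may be captured by chromium before the cyclopropane opens, which would close a spiro five-membered ring; the alkylchromium may be protonated or lose hydride before it cyclises; or facial selectivity at the aldehyde may be poor. The fallback uses known chemistry, sets out from allylic alcohol 11 and comes back at 17. Johnson–Claisen rearrangement of 11 (MeC(OEt)3, cat. EtCO2H, 140 °C) transposes the allyl unit and gives the diester F1, which already carries the exocyclic methylene and a CH2CH2CO2Et arm. Dieckmann condensation (KOt-Bu, THF, 0 °C; aq. HCl), in which only the ethyl ester can enolise, forms the same ring bond and gives the β-keto ester F2. Krapcho dealkoxycarbonylation (LiCl, wet DMSO, 150 °C) gives the ketone F3. NaBH4 (MeOH, 0 °C) should deliver hydride axially and return the equatorial alcohol 17. If step 11 closes the ring but gives the wrong carbinol epimer, oxidation to F3 and the same reduction corrects it.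

Second: step 5. The acid co-catalyst may protodesilylate the ketene acetal faster than it adds, 1,2-addition may compete, or facial selectivity may be low. The fallback sets out from enal 7 and comes back at 9. Luche reduction gives the allylic alcohol F4, and ClCO2Me/pyridine gives the methyl carbonate F5. Iridium-catalysed branched-selective asymmetric allylic alkylation with the same ketene acetal 8 ([Ir(cod)Cl]2, chiral phosphoramidite ligand, THF, rt) gives the vinyl ester F6. Hydroboration–oxidation of its monosubstituted alkene (9-BBN, THF; NaBO3·4H2O) gives the primary alcohol F7, and Dess–Martin oxidation (NaHCO3, CH2Cl2) gives 9.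

Third: step 8. The zinc carbenoid may also cyclopropanate the trisubstituted alkenes, or the δ-hydroxy ester may lactonise under the Lewis acidic zinc conditions before or after cyclopropanation. The fallback sets out from 10 and comes back at 12. Corey–Chaykovsky cyclopropanation of the electron-poor 2-substituted acrolein 10 with dimethylsulfoxonium methylide (Me3S(O)I, NaH, DMSO, rt), a nucleophilic reagent that cannot attack the unactivated alkenes, gives the cyclopropanecarbaldehyde F8. NaBH4 (MeOH, 0 °C) reduces F8 to 12.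

**Further compounds**
F1 | step 11 | 7-ethyl 1-methyl (3R)-3-[(3E,7E)-9-(TBDPS-oxy)-3,7-dimethylnona-3,7-dien-1-yl]-2,2-dimethyl-4-methylideneheptanedioate | COC(=O)C(C)(C)[C@@H](C(=C)CCC(=O)OCC)CC/C(C)=C/CC/C(C)=C/CO[Si](c1ccccc1)(c1ccccc1)C(C)(C)C
F2 | step 11 | ethyl (4R)-4-[(3E,7E)-9-(TBDPS-oxy)-3,7-dimethylnona-3,7-dien-1-yl]-3,3-dimethyl-5-methylidene-2-oxocyclohexane-1-carboxylate (C1 epimers) | C=C1CC(C(=O)OCC)C(=O)C(C)(C)[C@@H]1CC/C(C)=C/CC/C(C)=C/CO[Si](c1ccccc1)(c1ccccc1)C(C)(C)C
F3 | step 11 | (3R)-3-[(3E,7E)-9-(TBDPS-oxy)-3,7-dimethylnona-3,7-dien-1-yl]-2,2-dimethyl-4-methylidenecyclohexan-1-one | C=C1CCC(=O)C(C)(C)[C@@H]1CC/C(C)=C/CC/C(C)=C/CO[Si](c1ccccc1)(c1ccccc1)C(C)(C)C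
F4 | step 5 | (2E,6E,10E)-12-(TBDPS-oxy)-6,10-dimethyldodeca-2,6,10-trien-1-ol | OC/C=C/CC/C(C)=C/CC/C(C)=C/CO[Si](c1ccccc1)(c1ccccc1)C(C)(C)C
F5 | step 5 | (2E,6E,10E)-12-(TBDPS-oxy)-6,10-dimethyldodeca-2,6,10-trien-1-yl methyl carbonate | COC(=O)OC/C=C/CC/C(C)=C/CC/C(C)=C/CO[Si](c1ccccc1)(c1ccccc1)C(C)(C)C
F6 | step 5 | methyl (3R,6E,10E)-12-(TBDPS-oxy)-3-ethenyl-2,2,6,10-tetramethyldodeca-6,10-dienoate | COC(=O)C(C)(C)[C@@H](C=C)CC/C(C)=C/CC/C(C)=C/CO[Si](c1ccccc1)(c1ccccc1)C(C)(C)C
F7 | step 5 | methyl (3R,6E,10E)-12-(TBDPS-oxy)-3-(2-hydroxyethyl)-2,2,6,10-tetramethyldodeca-6,10-dienoate | COC(=O)C(C)(C)[C@@H](CCO)CC/C(C)=C/CC/C(C)=C/CO[Si](c1ccccc1)(c1ccccc1)C(C)(C)C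
F8 | step 8 | methyl (3R,6E,10E)-12-(TBDPS-oxy)-3-(1-formylcyclopropyl)-2,2,6,10-tetramethyldodeca-6,10-dienoate | COC(=O)C(C)(C)[C@@H](C1(C=O)CC1)CC/C(C)=C/CC/C(C)=C/CO[Si](c1ccccc1)(c1ccccc1)C(C)(C)C
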